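Its constants were set for the occasion, and the outcome is calculated.

In violet the first step, with free catalyst held at its charge, gives substrate a half-life of 8.2 h, and 20 h of that suggests 81.5 % conversion; but free catalyst does not stay at its charge.

    substrate + free catalyst → catalyst intermediate A (k1 = 0.069 /M/s)
    catalyst intermediate A → catalyst intermediate B (k2 = 0.0098 /s)
    catalyst intermediate B ⇌ free catalyst + target (K3 = 0.86 M, k3 = 0.0073 /s)

the same everywhere: free catalyst 0.2 mol%
- violet: substrate 0.17 M; time 20 h; everything together in a closed stirred flask, run for 20 h
- blue: substrate 0.17 M; a single well-mixed tank run continuously and read at steady state, 200 h in it on average
- grey: substrate 0.17 M (fed, over 10.0 h); time 20 h; a stirred flask in which substrate is dosed at a steady rate over 10.0 h without added volume, worked up at 20 h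
- amber: substrate 0.17 M; one stirred flow tank at steady state, fed with the mixture as stated, mean residence time 20 h

- the stated concentrations are those of everything mixed, before any reaction; amounts are the same in each set-up
- the feed brings no volume worth counting
- run time (violet): 20 h

- the set-up with the highest amount of target at the outlet or at the end, in percent of the substrate put in ("none" if the first two lie within 2 percentage points) (violet / blue / grey / amber / none)
- amount of target at the outlet or at the end, in percent of the substrate put in, violet
- amount of target at the outlet or at the end, in percent of the substrate put in, blue
- amount of target at the outlet or at the end, in percent of the substrate put in, grey
- amount of target at the outlet or at the end, in percent of the substrate put in, amber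

The next run has to be chosen: charge at once, dose, or run a tank. At the charged substrate concentration, one catalyst turn spends 85.3 s as free catalyst, then 102 s as catalyst intermediate A and 137 s as catalyst intermediate B by the forward step. The two bound forms together hold the catalyst longer than the free form does, and the three times lie within a factor of 1.61, so no single step is rate-limiting at this concentration. Since the half-life of catalyst intermediate B by its forward step is far shorter than that of substrate by step 1, the catalyst forms follow substrate from moment to moment.

The waiting time equals the bound time at the half-saturation concentration, c_half = 0.0606 M, the Michaelis constant of this cycle. At fixed total catalyst, and with the return of target left aside, the rate tends to zero order in c(substrate) far above it and to first order far below it. The charge stands at 2.80 c_half, so the free share at the start of violet is 26.3 %.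

My own reckoning follows. The rate falls from that start as substrate is used, and the return of target lowers it further, so violet stays under 44.4 %. Grey and amber hold c(substrate) below the charge, so that bound covers them too. By this reckoning blue stands beyond a conversion of 0.5: at that conversion the rate, carried over 200 h, comes to 338 % of the charge, more than the 0.5 of the charge that the tank has to turn over there. My choice is therefore the long tank, and no dosing.

The forecast gives 40.6 % for violet, 92.3 % for blue, 34.9 % for grey and 37.2 % for amber, with blue best, and calls the reaction “effectively irreversible, with mild product inhibition”.

The simulation gives 40.7 % for violet, 92.3 % for blue, 34.9 % for grey and 37.3 % for amber, so blue stands highest. The blue tank holds substrate at 0.0130 M, which is 0.215 c_half. The amber tank, reckoned from its yield, holds about 0.107 M, which is 1.77 c_half.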